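The leftover of the oak run, 2% of ring at 40.0 min, is too small to read much from, so we must ask which readings can carry a rate.

| flask | starting material | remark | time |
|---|---|---|---|
| oak | 0.30 M | run made earlier |  |
| flask | 0.15 M |  | 2.0 h |

oak run (percent of the starting material charged)

| time / min | ring / % |
|---|---|
| 6.00 | 19 |
| 12.0 | 12 |
| 20.0 | 6 |
| 25.0 | 3 |
| 30.0 | 4 |
| 40.0 | 2 |

(standard deviation of a reading: 1.5 percentage points)

- the earlier runs were read with a standard deviation of 1.5 percentage points

1. the moment within 2.0 h at which there is most ring
2. the amount of ring, in percent of the starting material charged, at that time

We take ring as an intermediate made from the starting material, and we get its fall rate in the oak run in two ways. The readings at 6.00 min and 20.0 min give 0.0823 min⁻¹, while those at 25.0 min and 40.0 min give 0.0270 min⁻¹, which is slower. The two part, and the late pair is the one we set aside: its last reading stands close to the scatter of 1.5 points, and the reading at 30.0 min, 4%, lies above the earlier 3%.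

Running the earlier rate back from the first reading to the moment of charging gives the fall-line ceiling, 31.1%: the height at the start of the line along which ring falls. If ring in the oak run falls first-order at this rate, then before the first reading, while starting material feeds it, ring stands under this line. If making ring is first-order too, percentages do not move with the charge, so we expect the flask at 0.15 M to peak at or before about 6.00 min, between 19% and 31.1%.

The forecast differs, with 100% at 0 h: “The ring is the starting material”.

The flask gives 23.6% at 5.86 min.

    starting material → ring (k = 0.120 min⁻¹)
    ring → over-reaction product (k = 0.140 min⁻¹)
    ring ⇌ isomer of the product (K = 1.90, k = 0.0170 min⁻¹)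
    2 starting material → open dimer (k = 0.480 L mol⁻¹ min⁻¹)

The best of the flask at 0.15 M lies under the ceiling by 7.5 points. Against the 19.5% that the oak run holds at its highest without the scatter, changing the charge alone gives 23.6%, so the percentage did move with the charge. The same ceiling held against the neighbour charged with 0.037 M leaves a gap of 2 points: that neighbour's best is 29.2%. At 2.00 h that neighbour holds 12.4% of its charge as open dimer, against 34.3% in the flask at 0.15 M.

(The earlier runs and the new flask are calculated for substances that don't exist; the scatter is artificial.)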